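**Numbering used throughout:** 1 2,5-dimethylresorcinol; 2 its formyl derivative; 3 the chloro aldehyde; 4 the dibenzyl aldehyde; 5 the ring B acid; 6 methyl acetoacetate; 7 the ring B acid chloride; 8 the enol ester; 9 the silyloxy diene; 10 methyl but-2-ynoate; 11 the cycloadduct; 12 the dibenzyl depside; 13 the target.

## Analysis of the target

Target 13 is a depside: two benzene rings joined through a single aryl ester, with no further ring and no stereocentre, so the problem is one of substitution pattern and chemoselectivity only. Ring A is a methyl orsellinate unit, numbered here C1 (CO2CH3), C2 (CH3), C3 (H), C4 (acyloxy oxygen), C5 (H) and C6 (OH). Ring B is a fully substituted benzoyl group with C1' (carbonyl), C2' (CH3), C3' (Cl), C4' (OH), C5' (CH3) and C6' (OH). The inter-ring ester is an activated aryl ester and the most fragile bond, open to cleavage or transesterification by alkoxide, hydroxide or amines; the methyl ester at C1, the three phenols and the reducible aryl chloride must also come through intact. The difficulty lies in three places: the ring B carbonyl sits between two ortho substituents and is a hindered acyl donor, the acyl group must end on the C4 oxygen and not on the C6 oxygen, and the chlorine must be placed unambiguously on a hexasubstituted ring. The strategy rests on the fact that C3–C4–C5–C6 of ring A, with the oxygens on C4 and C6, are the four carbons and two of the oxygens of 6 (CH3 to C3, ketone to C4, CH2 to C5, ester carbon to C6), while C1–C2 with their ester and methyl groups are the alkyne carbons of 10. The C4 oxygen therefore exists as an enol oxygen of 6 before ring A does, and it can take up the hindered ring B acyl group at that stage, after which ring A is grown around it.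

## Retrosynthetic reasoning

**13 to 12.** The two O–CH2Ph bonds at C4' and C6' are cut last. The ring B phenols must be masked through acid chloride formation, amide base and prolonged heating, and benzyl ethers are inert to all three. They can be removed by a Lewis acid, which spares the aryl chloride where hydrogenolysis might not. The forward step must leave both esters alone and must not let benzyl cations alkylate ring A.

**12 to 9 and 10 (through 11).** Ring A is cut at C2–C3 and C6–C1. This is the only pair of bonds that divides the ring into a four-carbon piece carrying both oxygens (derived from 6) and a two-carbon piece carrying the ester and the methyl group (10). Both pieces are already at the oxidation level of the arene, so aromatization needs only the loss of the methoxy and silyl groups from C6 of 11. What is gained is that the inter-ring ester never has to be made on an aromatic diol: there is no choice between the C4 and C6 hydroxyls, because the C6 hydroxyl is created by the ring closure itself. The forward reaction must join the CH2 end of the diene to the methyl-bearing alkyne carbon and must leave the enol ester untouched.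

**9 to 8.** The O–Si bond is cut and a γ-hydrogen restored. The forward step is a kinetic γ-deprotonation with O-silylation of the extended enolate; it must proceed without acyl transfer, without loss of the carboxylate and without attack on either ester.

**8 to 7 and 6; 7 from 5.** The enol ester C(=O)–O bond is cut. The enol oxygen of 6 is unhindered and far more reactive than a phenol, which is why the hindered acyl group is attached here. The forward step must give O- and not C-acylation.

**5 back to 1.** The remaining changes are functional group operations on ring B: the acid from aldehyde 4 by a mild aldehyde oxidation, the benzyl ethers from 3, the C3'–Cl bond from 2, and the C1' formyl carbon from 1. Compound 1 already holds both methyl groups and both oxygens in the right relation and has two equivalent free positions, so the first substitution cannot give isomers and the second has only one site left. Formylation comes first because it needs the more activated ring; chlorination then fills the last position.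

## Alternatives that were turned down

Alternative 1: Both bonds at the depside carbonyl carbon are cut, C1'–C(=O) and C(=O)–O(C4). This leaves the ring B iodide 1-chloro-3-iodo-4,6-bis(methoxymethoxy)-2,5-dimethylbenzene A1, the ring A diol methyl 2,4-dihydroxy-6-methylbenzoate A2 and carbon monoxide A3. In the forward key step a phosphine-ligated zerovalent palladium catalyst would insert into the C–I bond of A1, A3 would insert to give an aroylpalladium species, and the C4 phenoxide of A2, formed with a tertiary amine, would intercept it to give methyl 4-{[3-chloro-4,6-bis(methoxymethoxy)-2,5-dimethylbenzoyl]oxy}-2-hydroxy-6-methylbenzoate A4. A4 is the bis(methoxymethyl) ether of the target, and mild acid would then free its ring B phenols.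
- For: this is the most convergent plan. A2 is ring A ready-made, A1 should need about three steps from 1, no strong base is involved, and the preference of orsellinates such as A2 for reaction at the non-chelated C4 hydroxyl is well established.
- Against: the C–I carbon of A1 is flanked by a methyl and an alkoxy group, so the aroylpalladium intermediate is hindered exactly where a weakly nucleophilic phenoxide has to attack. Reduction of the C–I bond and slow turnover are the expected failure modes, and pressurised A3 has to be handled.
- Comparison: on step count and convergence this plan is stronger (about five steps to the target through A4 against eight), and all its steps are of known types. The chosen route offers instead an ester bond made by acid chloride chemistry on an unhindered enol oxygen, no selection between two phenols, no gas handling, and ring A built from two commodity esters.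

Alternative 2: Ring B is opened at C1'–C2', which turns it into the open-chain aryl ester methyl 2-hydroxy-6-methyl-4-[(4-methyl-3,5,7-trioxooctanoyl)oxy]benzoate A5. In the forward key step a tertiary amine would enolize chain C2 of A5, this carbon would add to the C7 ketone, and acid would drive loss of water and enolization to methyl 4-[(2,4-dihydroxy-3,6-dimethylbenzoyl)oxy]-2-hydroxy-6-methylbenzoate A6. A6 lacks the chlorine and would have to be chlorinated at C3' afterwards.
- For: the plan copies the polyketide origin of such rings, the ring B hydroxyls of A6 arise from ketones and need no protection, and the C5' methyl group is carried in the chain of A5.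
- Against: A5 is an aryl β-keto ester with a phenoxide leaving group, so O-cyclization of a chain enol onto the ester carbonyl with expulsion of A2 competes with the aldol closure. Other enolization modes of a 3,5,7-triketone lead to isomeric rings, and making the triketo acid and attaching it to a phenol is a multistep task of its own. The closing chlorination must choose C3' of A6 over C3 and C5 of ring A and stop at one chlorine.
- Comparison: if the folding of A5 worked it would need fewer protecting-group operations, which is a point in its favour. The chosen route closes the simpler ring A, where only one regiochemical question arises, and introduces the chlorine on 2, where only one position is open.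

Alternative 3: Three bonds of ring B are cut, C4'–C5', C6'–C1' and C3'–C4'. This leaves the diazo keto ester methyl 4-{[(4E)-5-chloro-2-diazo-4-methyl-3-oxopent-4-enoyl]oxy}-2-hydroxy-6-methylbenzoate A7 and the siloxyalkyne triisopropyl(prop-1-yn-1-yloxy)silane A8. In the forward key step irradiation of A7 would set off a Wolff rearrangement, the ketene function so formed would add A8 in a [2+2] fashion, and on warming the four-membered ring would open and reclose in a six-electron process. After enolization this would give the ring B phenol methyl 4-({3-chloro-4-hydroxy-2,5-dimethyl-6-[(triisopropylsilyl)oxy]benzoyl}oxy)-2-hydroxy-6-methylbenzoate A9. A9 is the C6'-O-triisopropylsilyl ether of the target, and fluoride would then remove its silyl group.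
- For: one operation places all six substituents of ring B in A9, chlorine included, with regiochemistry set by the polarity of ketene and ynol ether. No late chlorination is needed and the depside ester is present from A7 onwards.
- Against: A7 combines a diazo group, a β-chlorovinyl ketone that is open to addition–elimination, and a free ring A phenol, a nucleophile that could divert the cascade by intermolecular capture right after the Wolff rearrangement. Ketenes carrying an ester substituent are less proven in this annulation than simple ones. A7 and A8 each need several steps, photochemical equipment is required, and a desilylation of A9 is added.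
- Comparison: in density of bond formation on the crowded ring this plan, ending in A9, is stronger than the chosen one, which takes the ring B skeleton from 1. The chosen route offers cheap starting materials, thermal chemistry without diazo compounds, and fewer steps overall.

Key step: step 7

Assumption on the chemistry: 8 is drawn as the E enol ester and 9 as the Z ketene acetal; the other geometric isomers are expected to serve equally, because neither double-bond geometry survives into the aromatic ring.

## Route

Step 1
Reactants: 1 2,5-dimethylbenzene-1,3-diol (2,5-dimethylresorcinol)
Product: 2 2,4-dihydroxy-3,6-dimethylbenzaldehyde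
Conditions: POCl3, DMF, 0 °C to rt; then H2O, 50 °C
Reagents that add atoms: N,N-dimethylformamide, CN(C)C=O; water, O
Why: Vilsmeier–Haack formylation; the two free ring positions of 1 are equivalent and each is ortho to one hydroxyl and para to the other, so only one aldehyde can form, and the formyl group deactivates the ring against a second substitution. Any aryl formate formed at oxygen should be hydrolysed in the aqueous stage.

Step 2
Reactants: 2 2,4-dihydroxy-3,6-dimethylbenzaldehyde
Product: 3 3-chloro-4,6-dihydroxy-2,5-dimethylbenzaldehyde
Conditions: SO2Cl2 (1.05 equiv), Et2O, 0 °C
Reagents that add atoms: sulfuryl chloride, O=S(=O)(Cl)Cl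
Why: Electrophilic aromatic chlorination; 2 has a single ring hydrogen, ortho to one hydroxyl and para to the other, so one equivalent of reagent at low temperature should chlorinate there, and the limited charge guards against ipso attack and dienone formation.

Step 3
Reactants: 3 3-chloro-4,6-dihydroxy-2,5-dimethylbenzaldehyde
Product: 4 4,6-bis(benzyloxy)-3-chloro-2,5-dimethylbenzaldehyde
Conditions: BnBr (2.5 equiv), K2CO3, Bu4NI (cat.), DMF, 60 °C
Reagents that add atoms: benzyl bromide, BrCc1ccccc1
Why: Williamson ether synthesis; both phenols are acidified by the ortho or para formyl group and are deprotonated by K2CO3, and iodide catalysis with mild heating should overcome the flanking substituents. Benzyl is chosen because it withstands the amide base and the heating that follow.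

Step 4
Reactants: 4 4,6-bis(benzyloxy)-3-chloro-2,5-dimethylbenzaldehyde
Product: 5 4,6-bis(benzyloxy)-3-chloro-2,5-dimethylbenzoic acid
Conditions: NaClO2, NaH2PO4, 2-methylbut-2-ene, t-BuOH/THF/H2O, rt
Reagents that add atoms: sodium chlorite, [Na+].[O-]Cl=O
Why: Pinnick oxidation; chlorous acid oxidises hindered, electron-rich aldehydes without touching benzyl ethers, and the ring is fully substituted, so the hypochlorite by-product, scavenged by the alkene, cannot chlorinate it.

Step 5
Reactants: 5 4,6-bis(benzyloxy)-3-chloro-2,5-dimethylbenzoic acid; 6 methyl acetoacetate (methyl 3-oxobutanoate)
Product: 8 methyl (2E)-3-{[4,6-bis(benzyloxy)-3-chloro-2,5-dimethylbenzoyl]oxy}but-2-enoate, via aroyl chloride 7 (not isolated)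
Conditions: (COCl)2, DMF (cat.), CH2Cl2, 0 °C to rt; evaporate; then 6 (1.5 equiv), Et3N (2 equiv), DMPU–CH2Cl2, 0 °C to rt
Reagents that add atoms: none
Why: Acid chloride formation followed by O-acylation of the triethylammonium enolate of 6. Attack through oxygen is favoured by a hard, sterically encumbered acyl chloride, by a loosely paired enolate in a dipolar aprotic medium, and by the absence of a nucleophilic acyl-transfer catalyst that could mediate O-to-C migration.

Step 6
Reactants: 8 methyl (2E)-3-{[4,6-bis(benzyloxy)-3-chloro-2,5-dimethylbenzoyl]oxy}but-2-enoate
Product: 9 (3Z)-4-methoxy-4-[(trimethylsilyl)oxy]buta-1,3-dien-2-yl 4,6-bis(benzyloxy)-3-chloro-2,5-dimethylbenzoate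
Conditions: lithium diisopropylamide (1.1 equiv), Me3SiCl (1.5 equiv, present from the start), THF, −78 °C to 0 °C; evaporate, pentane, filter
Reagents that add atoms: chlorotrimethylsilane, C[Si](C)(C)Cl
Why: Kinetic γ-deprotonation of a β-oxygenated but-2-enoate and O-silylation of the extended enolate, the way 1,3-dioxygenated 1-silyloxybutadienes are made. The γ-methyl hydrogens are the most acidic in 8, the amide base is too hindered to add to either ester, and trapping by Me3SiCl already present should outrun acyl transfer or loss of carboxylate from the dienolate.

Step 7
Reactants: 9 (3Z)-4-methoxy-4-[(trimethylsilyl)oxy]buta-1,3-dien-2-yl 4,6-bis(benzyloxy)-3-chloro-2,5-dimethylbenzoate; 10 methyl but-2-ynoate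
Product: 12 methyl 4-{[4,6-bis(benzyloxy)-3-chloro-2,5-dimethylbenzoyl]oxy}-2-hydroxy-6-methylbenzoate, via cyclohexadiene cycloadduct 11 (not isolated)
Conditions: 10 (5 equiv), toluene, 120 °C, sealed tube
Reagents that add atoms: none
Why: Proposed new method: the closest known reaction type is the thermal Diels–Alder reaction of 1-alkoxy-1-silyloxybuta-1,3-dienes that carry an alkoxy or silyloxy group at C3 with alkynoates, followed by aromatization, and what is new here is the aroyloxy group at C3 of the diene. Diene 9 is a vinylogous silyl ketene acetal whose largest HOMO coefficient lies on the CH2 terminus, so this carbon bonds to the electrophilic β-carbon of 10 (ring A bond C3–C2) while the ketene acetal carbon bonds to the α-carbon (bond C6–C1) in a concerted but asynchronous [4+2] cycloaddition. Ring A is thus closed by intermolecular [4+2] union of one four-carbon and one two-carbon partner; in the stepwise limit the second bond would form by 6-(enolendo)-exo-trig attack of the allenolate α-carbon on the silyloxycarbenium carbon. Cycloadduct 11 carries a methyl silyl ketal at C6 and a CH2 group at C3, and ionization of the C6–OCH3 bond with silyl transfer to the departing methoxide releases methoxytrimethylsilane and a cyclohexadienone that tautomerizes to the C6 phenol of 12. No stereocentre has to be controlled, since the ketal carbon of 11 is formed racemic and becomes planar on aromatization. The regioselectivity needed (ester next to the new hydroxyl and para to the acyloxy group) is secured by the matched polarity of the donor-substituted diene and the acceptor-substituted alkyne. The chemoselectivity needed (survival of the enol ester) is supported by the C2' methyl and C6' benzyloxy groups, which shield the ring B carbonyl, and by the meta relation of the new hydroxyl to the acyloxy group, which excludes intramolecular acyl transfer. An excess of 10 in a sealed vessel is meant to offset the modest dienophilicity of a β-methyl ynoate and the weaker donor strength of an acyloxy group.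

Step 8
Reactants: 12 methyl 4-{[4,6-bis(benzyloxy)-3-chloro-2,5-dimethylbenzoyl]oxy}-2-hydroxy-6-methylbenzoate
Product: 13 methyl 4-[(3-chloro-4,6-dihydroxy-2,5-dimethylbenzoyl)oxy]-2-hydroxy-6-methylbenzoate
Conditions: BCl3 (4 equiv), C6HMe5 (4 equiv), CH2Cl2, −78 °C; then MeOH
Reagents that add atoms: none
Why: Lewis-acid cleavage of aryl benzyl ethers with a cation scavenger; BCl3 complexes the ether oxygens and the benzyl cations are captured by pentamethylbenzene before they can alkylate C3 or C5 of ring A. At −78 °C the aryl ester, the methyl ester and the aryl chloride should be inert, whereas hydrogenolysis would put the C3' chlorine at risk.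

## Compound list

1 | 2,5-dimethylbenzene-1,3-diol | Cc1cc(O)c(C)c(O)c1 | starting material
2 | 2,4-dihydroxy-3,6-dimethylbenzaldehyde | O=Cc1c(C)cc(O)c(C)c1O | intermediate
3 | 3-chloro-4,6-dihydroxy-2,5-dimethylbenzaldehyde | O=Cc1c(C)c(Cl)c(O)c(C)c1O | intermediate
4 | 4,6-bis(benzyloxy)-3-chloro-2,5-dimethylbenzaldehyde | O=Cc1c(C)c(Cl)c(OCc2ccccc2)c(C)c1OCc1ccccc1 | intermediate
5 | 4,6-bis(benzyloxy)-3-chloro-2,5-dimethylbenzoic acid | OC(=O)c1c(C)c(Cl)c(OCc2ccccc2)c(C)c1OCc1ccccc1 | intermediate
6 | methyl acetoacetate (methyl 3-oxobutanoate) | CC(=O)CC(=O)OC | starting material
7 | 4,6-bis(benzyloxy)-3-chloro-2,5-dimethylbenzoyl chloride (not isolated) | ClC(=O)c1c(C)c(Cl)c(OCc2ccccc2)c(C)c1OCc1ccccc1 | intermediate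
8 | methyl (2E)-3-{[4,6-bis(benzyloxy)-3-chloro-2,5-dimethylbenzoyl]oxy}but-2-enoate | C/C(OC(=O)c1c(C)c(Cl)c(OCc2ccccc2)c(C)c1OCc1ccccc1)=C\C(=O)OC | intermediate
9 | (3Z)-4-methoxy-4-[(trimethylsilyl)oxy]buta-1,3-dien-2-yl 4,6-bis(benzyloxy)-3-chloro-2,5-dimethylbenzoate | CO/C(O[Si](C)(C)C)=C/C(=C)OC(=O)c1c(C)c(Cl)c(OCc2ccccc2)c(C)c1OCc1ccccc1 | intermediate
10 | methyl but-2-ynoate | CC#CC(=O)OC | starting material
11 | methyl 4-{[4,6-bis(benzyloxy)-3-chloro-2,5-dimethylbenzoyl]oxy}-6-methoxy-2-methyl-6-[(trimethylsilyl)oxy]cyclohexa-1,4-diene-1-carboxylate (racemic at C6, not isolated) | COC(=O)C1=C(C)CC(OC(=O)c2c(C)c(Cl)c(OCc3ccccc3)c(C)c2OCc2ccccc2)=CC1(OC)O[Si](C)(C)C | intermediate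
12 | methyl 4-{[4,6-bis(benzyloxy)-3-chloro-2,5-dimethylbenzoyl]oxy}-2-hydroxy-6-methylbenzoate | COC(=O)c1c(C)cc(OC(=O)c2c(C)c(Cl)c(OCc3ccccc3)c(C)c2OCc2ccccc2)cc1O | intermediate
13 | methyl 4-[(3-chloro-4,6-dihydroxy-2,5-dimethylbenzoyl)oxy]-2-hydroxy-6-methylbenzoate | COC(=O)c1c(C)cc(OC(=O)c2c(C)c(Cl)c(O)c(C)c2O)cc1O | target

## Step count and least certain steps

Total step count: 8. Longest linear sequence: 8 steps (1 to 13); 6 and 10 are bought and enter at steps 5 and 7.

**Step 7 (key step, new method).** The most likely failure is that cycloaddition is slower than thermal decay of the diene: silyl migration from oxygen to carbon, hydrolysis back to 8 by traces of moisture, or oligomerization of 10. The cause would be that an acyloxy group donates less than a silyloxy group and that a β-methyl ynoate is a sluggish dienophile. Incomplete aromatization of 11 is a lesser concern.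

**Step 6.** The lithium dienolate of 8 may undergo acyl transfer from oxygen to carbon (a vinylogous anionic Fries-type shift) or β-elimination of the hindered carboxylate. Lateral deprotonation of the C2' methyl group next to the ester carbonyl may also compete, and the silyl group may be lost by hydrolysis during isolation. The fallback gives up acylation before ring formation; it sets out from 5 and returns at 12. Acid 5 is activated with trifluoroacetic anhydride in toluene as 4,6-bis(benzyloxy)-3-chloro-2,5-dimethylbenzoic trifluoroacetic anhydride F2, which acylates the C4 hydroxyl of methyl 2,4-dihydroxy-6-methylbenzoate F1 (bought) to give 12.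

**Step 5.** Acylation may take place at carbon and not at oxygen, or the hindered acid chloride may react so slowly that hydrolysis on work-up returns 5.

**Step 8.** The Lewis acid may cleave the depside ester or the methyl ester through the chelate it forms with the C6 hydroxyl and the C1 ester. Cleavage of the hindered, non-chelated C4' ether may stay incomplete, and benzyl cations may alkylate ring A if scavenging is too slow. The fallback changes from Lewis-acid dealkylation to hydrogenolysis; it sets out from 12 and returns at 13. Compound 12 is treated with H2 (1 atm) and Pd/C in ethyl acetate at rt, and the reaction is stopped after uptake of two equivalents, before the aryl chloride is reduced. This detour makes no compound outside the list and is entered as F0.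

## Further compounds

F1 | step 6 | methyl 2,4-dihydroxy-6-methylbenzoate | COC(=O)c1c(C)cc(O)cc1O
F2 | step 6 | 4,6-bis(benzyloxy)-3-chloro-2,5-dimethylbenzoic trifluoroacetic anhydride | O=C(OC(=O)C(F)(F)F)c1c(C)c(Cl)c(OCc2ccccc2)c(C)c1OCc1ccccc1
F0 | step 8 | none | none
A1 | alternative 1 | 1-chloro-3-iodo-4,6-bis(methoxymethoxy)-2,5-dimethylbenzene | Ic1c(C)c(Cl)c(OCOC)c(C)c1OCOC
A2 | alternative 1 | methyl 2,4-dihydroxy-6-methylbenzoate | COC(=O)c1c(C)cc(O)cc1O
A3 | alternative 1 | carbon monoxide | [C-]#[O+]
A4 | alternative 1 | methyl 4-{[3-chloro-4,6-bis(methoxymethoxy)-2,5-dimethylbenzoyl]oxy}-2-hydroxy-6-methylbenzoate | COC(=O)c1c(C)cc(OC(=O)c2c(C)c(Cl)c(OCOC)c(C)c2OCOC)cc1O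
A5 | alternative 2 | methyl 2-hydroxy-6-methyl-4-[(4-methyl-3,5,7-trioxooctanoyl)oxy]benzoate (racemic, configurationally labile) | COC(=O)c1c(C)cc(OC(=O)CC(=O)C(C)C(=O)CC(C)=O)cc1O
A6 | alternative 2 | methyl 4-[(2,4-dihydroxy-3,6-dimethylbenzoyl)oxy]-2-hydroxy-6-methylbenzoate | COC(=O)c1c(C)cc(OC(=O)c2c(C)cc(O)c(C)c2O)cc1O
A7 | alternative 3 | methyl 4-{[(4E)-5-chloro-2-diazo-4-methyl-3-oxopent-4-enoyl]oxy}-2-hydroxy-6-methylbenzoate | COC(=O)c1c(C)cc(OC(=O)C(=[N+]=[N-])C(=O)/C(C)=C/Cl)cc1O
A8 | alternative 3 | triisopropyl(prop-1-yn-1-yloxy)silane | CC#CO[Si](C(C)C)(C(C)C)C(C)C
A9 | alternative 3 | methyl 4-({3-chloro-4-hydroxy-2,5-dimethyl-6-[(triisopropylsilyl)oxy]benzoyl}oxy)-2-hydroxy-6-methylbenzoate | COC(=O)c1c(C)cc(OC(=O)c2c(C)c(Cl)c(O)c(C)c2O[Si](C(C)C)(C(C)C)C(C)C)cc1O
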